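Ring A is disconnected at C2–C3. Its quaternary C3, held between the C2 and C4 carbonyl carbons, is what remains when the acyl carbon of an α,β-epoxy ketone shifts onto the distal epoxide carbon. One Lewis-acid step therefore makes the C2–C3 bond, enlarges a cyclopentenone to the six-membered ring A and sets C3 by inversion at an epoxide carbon. The substrate is the (2S,3S) spiro epoxide of a Z-alkylidene 2-bromo-3-methoxycyclopentenone, made by hydroxyl-directed epoxidation of an enantioenriched allylic alcohol. The bromine keeps C1 and C5 distinct and later becomes the hexanoyl group; ring B is joined last through a methylene bridge at C5.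

Key step: step 8

Remark: ring A is numbered as in the target (C1 carries the hexanoyl group, C3 is the quaternary carbon, C5 carries the methylene bridge); enolised polyketones are written as one tautomer; compounds 1, 5, 12 and 16 are assumed to be purchasable.

Remark: the stereochemical bookkeeping of the planned epoxy ketone 9 and its rearrangement product 10 was checked and is consistent: inversion at the (2S) epoxide carbon of 9 gives the (R) quaternary carbon of 10, which is the configuration of the target.

Step 1
Reactants: 1 3-methoxycyclopent-2-en-1-one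
Product: 2 2-bromo-3-methoxycyclopent-2-en-1-one
Conditions: N-bromosuccinimide, CH2Cl2, 0 °C → rt
Reagents that add atoms: N-bromosuccinimide, O=C1CCC(=O)N1Br
Why: Electrophilic bromination of the vinylogous ester at its nucleophilic α-carbon followed by loss of a proton is a standard halogenation of 3-alkoxy enones, and no stereocentre is formed.

Step 2
Reactants: 2 2-bromo-3-methoxycyclopent-2-en-1-one
Product: 3 5-acetyl-2-bromo-3-methoxycyclopent-2-en-1-one
Conditions: LiN(i-Pr)2 (2.2 equiv), THF, −78 °C; 1-acetyl-1H-benzotriazole, −78 → 0 °C; aq. NH4Cl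
Reagents that add atoms: 1-acetyl-1H-benzotriazole, CC(=O)n1nnc2ccccc12
Why: Kinetic α′-deprotonation of the 3-alkoxy enone at C5 and Claisen-type C-acylation of the lithium enolate with an N-acylbenzotriazole should give the β-diketone, the second equivalent of base absorbing the acidic product proton, and the new C5 centre is enolised and of no consequence.

Step 3
Reactants: 3 5-acetyl-2-bromo-3-methoxycyclopent-2-en-1-one
Product: 4 (1Z)-1-(3-bromo-4-methoxy-2-oxocyclopent-3-en-1-ylidene)ethyl trifluoromethanesulfonate
Conditions: Tf2O, aq. LiOH, toluene, 0–5 °C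
Reagents that add atoms: trifluoromethanesulfonic anhydride, O=S(=O)(OS(=O)(=O)C(F)(F)F)C(F)(F)F
Why: Enol triflate formation from a β-dicarbonyl compound through the lithium-chelated, U-shaped enolate should place the triflate on the acetyl oxygen, which carries most of the charge because the vinylogous ester carbonyl is the weaker acceptor, and syn to the ring carbonyl, which defines the Z geometry of the tetrasubstituted olefin.

Step 4
Reactants: 4 (1Z)-1-(3-bromo-4-methoxy-2-oxocyclopent-3-en-1-ylidene)ethyl trifluoromethanesulfonate; 5 4,4,5,5-tetramethyl-2-(3-methylbut-2-en-1-yl)-1,3,2-dioxaborolane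
Product: 6 (5Z)-2-bromo-3-methoxy-5-(5-methylhex-4-en-2-ylidene)cyclopent-2-en-1-one
Conditions: PdCl2(dppf) (5 mol %; dppf = 1,1′-bis(diphenylphosphino)ferrocene), CsF, THF, 60 °C
Reagents that add atoms: none
Why: Suzuki–Miyaura coupling of the activated β-keto alkenyl triflate (far more reactive than the ring bromide) with the allylboronate should proceed with retention of olefin geometry, and with the bidentate ligand the allylpalladium intermediate reductively eliminates at its unsubstituted terminus, so the prenyl group enters linear and cis to the ring carbonyl.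

Step 5
Reactants: 6 (5Z)-2-bromo-3-methoxy-5-(5-methylhex-4-en-2-ylidene)cyclopent-2-en-1-one
Product: 7 (1R,5Z)-2-bromo-3-methoxy-5-(5-methylhex-4-en-2-ylidene)cyclopent-2-en-1-ol
Conditions: (R)-1-methyl-3,3-diphenyltetrahydro-1H,3H-pyrrolo[1,2-c][1,3,2]oxazaborole (the (R)-CBS catalyst, 20 mol %), catecholborane, toluene, −78 → −40 °C
Reagents that add atoms: none
Why: In this Corey–Bakshi–Shibata reduction the catalyst boron can bind only the carbonyl lone pair on the bromine side, because the Z-allylic methylene lies in the ring plane against the other lone pair, so the alkylidene arm acts as the large group and the (R)-catalyst should deliver hydride to the face that gives the (1R)-alcohol, while catecholborane leaves the prenyl olefin and the vinyl bromide untouched.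

Step 6
Reactants: 7 (1R,5Z)-2-bromo-3-methoxy-5-(5-methylhex-4-en-2-ylidene)cyclopent-2-en-1-ol
Product: 8 (2S,3R,4R)-5-bromo-6-methoxy-2-methyl-2-(3-methylbut-2-en-1-yl)-1-oxaspiro[2.4]hept-5-en-4-ol
Conditions: VO(acac)2 (5 mol %), t-BuOOH (decane), CH2Cl2, 0 °C → rt
Reagents that add atoms: tert-butyl hydroperoxide, CC(C)(C)OO
Why: Vanadium-catalysed hydroxyl-directed epoxidation should deliver oxygen to the electron-rich tetrasubstituted exocyclic olefin on the face of the hydroxyl group, so both epoxide stereocentres follow from the carbinol configuration and the Z geometry, the remote prenyl olefin and the bromine-deactivated enol ether reacting more slowly.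

Step 7
Reactants: 8 (2S,3R,4R)-5-bromo-6-methoxy-2-methyl-2-(3-methylbut-2-en-1-yl)-1-oxaspiro[2.4]hept-5-en-4-ol
Product: 9 (2S,3S)-5-bromo-6-methoxy-2-methyl-2-(3-methylbut-2-en-1-yl)-1-oxaspiro[2.4]hept-5-en-4-one
Conditions: Dess–Martin periodinane, pyridine, CH2Cl2, 0 °C → rt
Reagents that add atoms: none
Why: Buffered Dess–Martin oxidation of the secondary allylic alcohol should restore the ketone without touching the epoxide or either olefin, and the carbinol stereocentre, having served as a relay, is removed.

Step 8
Reactants: 9 (2S,3S)-5-bromo-6-methoxy-2-methyl-2-(3-methylbut-2-en-1-yl)-1-oxaspiro[2.4]hept-5-en-4-one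
Product: 10 (2R)-4-bromo-5-methoxy-2-methyl-2-(3-methylbut-2-en-1-yl)cyclohex-4-ene-1,3-dione
Conditions: BF3·OEt2 (1.5 equiv), CH2Cl2, −78 → −30 °C
Reagents that add atoms: none
Why: BF3 binds the epoxide oxygen and the C–O bond at the exocyclic fully substituted carbon, which is remote from the carbonyl, lengthens while the ring carbonyl carbon C2 moves from the spiro carbon to the rear face of that carbon and the spiro carbon collapses to the C4 ketone. The closest known reaction type is the Lewis-acid semipinacol rearrangement of α,β-epoxy ketones to 1,3-diketones by 1,2-acyl migration, which is established for the ring enlargement of 2-alkylidenecycloalkanone oxides. Ring A is closed by a one-carbon ring expansion in which a bond of the five-membered ring migrates, not by cyclisation of a chain end, so no ring-closure rule applies. The new quaternary centre C3 is set by inversion at the (2S) epoxide carbon, whose configuration came from the Z olefin and the directed epoxidation of (1R)-7, and the spiro stereocentre disappears. The step needs acyl rather than C5-methylene migration and a bond shift concerted with ionisation: the higher migratory aptitude of an acyl group (here a donor-substituted vinylogous ester carbonyl), the instability of a cation next to the carbonyl and the low temperature should provide both, and the bromine on C1 prevents racemisation of the product through enol tautomers.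

Step 9
Reactants: 10 (2R)-4-bromo-5-methoxy-2-methyl-2-(3-methylbut-2-en-1-yl)cyclohex-4-ene-1,3-dione
Product: 11 (6R)-2-bromo-3,5-dimethoxy-6-methyl-6-(3-methylbut-2-en-1-yl)cyclohexa-2,4-dien-1-one
Conditions: HC(OMe)3, MeOH, p-toluenesulfonic acid monohydrate (cat.), rt
Reagents that add atoms: trimethyl orthoformate, COC(OC)OC
Why: Acid-catalysed enol ether formation at the C4 ketone (ketalisation and loss of methanol toward C5, the only enolisable side) removes the acidic C5 methylene before the basic palladium step, the C4 oxygen being the less hindered site, and the regioisomeric ether at the C2 oxygen, should some form, would converge in step 11.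

Step 10
Reactants: 11 (6R)-2-bromo-3,5-dimethoxy-6-methyl-6-(3-methylbut-2-en-1-yl)cyclohexa-2,4-dien-1-one; 12 pent-1-ene
Product: 14 (6R)-2-hexanoyl-3,5-dimethoxy-6-methyl-6-(3-methylbut-2-en-1-yl)cyclohexa-2,4-dien-1-one, via 9-pentyl-9-borabicyclo[3.3.1]nonane 13 (not isolated)
Conditions: 12 (slight excess), 9-BBN-H dimer, THF, 0 °C → rt; then 11, PdCl2(dppf) (5 mol %), K3PO4, CO (1 atm), THF–dioxane, 60 °C
Reagents that add atoms: carbon monoxide, [C-]#[O+]
Why: Anti-Markovnikov hydroboration of pent-1-ene gives the B-alkylborane, and carbonylative Suzuki–Miyaura coupling (oxidative addition of the electron-poor α-bromo enone, CO insertion to the acylpalladium species, base-assisted alkyl transfer from boron, reductive elimination) should install the hexanoyl ketone at C1 without affecting C3.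

Step 11
Reactants: 14 (6R)-2-hexanoyl-3,5-dimethoxy-6-methyl-6-(3-methylbut-2-en-1-yl)cyclohexa-2,4-dien-1-one
Product: 15 (4R)-2-hexanoyl-3,5-dihydroxy-4-methyl-4-(3-methylbut-2-en-1-yl)cyclohexa-2,5-dien-1-one
Conditions: 1 M aq. HCl, THF, rt → 40 °C
Reagents that add atoms: water, O
Why: Acid hydrolysis of the two vinylogous methyl esters (conjugate addition of water and loss of methanol), the C6 ether being doubly activated by the ring and hexanoyl carbonyls, should liberate the enolised triketone under conditions mild enough to spare the prenyl group, while the quaternary C3 cannot epimerise and C1 and C5 stay distinct.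

Step 12
Reactants: 16 1-(2,4,6-trihydroxyphenyl)butan-1-one
Product: 17 1-(2,6-dihydroxy-4-methoxyphenyl)butan-1-one
Conditions: Me2SO4 (1.0 equiv), K2CO3 (1.0 equiv), acetone, rt
Reagents that add atoms: dimethyl sulfate, COS(=O)(=O)OC
Why: Williamson etherification with one equivalent of dimethyl sulfate should occur at the 4-hydroxyl, the most acidic phenol and the only one not hydrogen-bonded to the ketone.

Step 13
Reactants: 17 1-(2,6-dihydroxy-4-methoxyphenyl)butan-1-one
Product: 18 1-{3-[(dimethylamino)methyl]-2,6-dihydroxy-4-methoxyphenyl}butan-1-one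
Conditions: aq. Me2NH (1.0 equiv), aq. CH2O (1.0 equiv), EtOH, 0 °C → rt
Reagents that add atoms: formaldehyde, C=O; dimethylamine, CNC
Why: Mannich aminomethylation of the electron-rich phloroglucinol ring takes place at one of its two equivalent free positions (between hydroxyl and methoxy) and is kept to monosubstitution by stoichiometry.

Step 14
Reactants: 15 (4R)-2-hexanoyl-3,5-dihydroxy-4-methyl-4-(3-methylbut-2-en-1-yl)cyclohexa-2,5-dien-1-one; 18 1-{3-[(dimethylamino)methyl]-2,6-dihydroxy-4-methoxyphenyl}butan-1-one
Product: 20 (4R)-2-[(3-butanoyl-2,4-dihydroxy-6-methoxyphenyl)methyl]-6-hexanoyl-3,5-dihydroxy-4-methyl-4-(3-methylbut-2-en-1-yl)cyclohexa-2,5-dien-1-one, via 6-butanoyl-5-hydroxy-3-methoxy-2-methylidenecyclohexa-3,5-dien-1-one 19 (not isolated)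
Conditions: toluene, 90 °C
Reagents that add atoms: none
Why: Proton transfer from the acidic triketone to the benzylic amine should trigger loss of dimethylamine to the ortho-quinone methide, which is captured by Michael addition of the C5 enol carbon of ring A (its only free nucleophilic ring carbon) with rearomatisation of ring B, forming the methylene bridge without creating a stereocentre or disturbing C3.

Compound list
1 | 3-methoxycyclopent-2-en-1-one | COC1=CC(=O)CC1 | starting material
2 | 2-bromo-3-methoxycyclopent-2-en-1-one | COC1=C(Br)C(=O)CC1 | intermediate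
3 | 5-acetyl-2-bromo-3-methoxycyclopent-2-en-1-one (enolised β-diketone, drawn as the diketone) | COC1=C(Br)C(=O)C(C(C)=O)C1 | intermediate
4 | (1Z)-1-(3-bromo-4-methoxy-2-oxocyclopent-3-en-1-ylidene)ethyl trifluoromethanesulfonate | COC1=C(Br)C(=O)/C(C1)=C(/C)OS(=O)(=O)C(F)(F)F | intermediate
5 | 4,4,5,5-tetramethyl-2-(3-methylbut-2-en-1-yl)-1,3,2-dioxaborolane (prenylboronic acid pinacol ester) | CC(C)=CCB1OC(C)(C)C(C)(C)O1 | starting material
6 | (5Z)-2-bromo-3-methoxy-5-(5-methylhex-4-en-2-ylidene)cyclopent-2-en-1-one | COC1=C(Br)C(=O)/C(C1)=C(/C)CC=C(C)C | intermediate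
7 | (1R,5Z)-2-bromo-3-methoxy-5-(5-methylhex-4-en-2-ylidene)cyclopent-2-en-1-ol | COC1=C(Br)[C@H](O)/C(C1)=C(/C)CC=C(C)C | intermediate
8 | (2S,3R,4R)-5-bromo-6-methoxy-2-methyl-2-(3-methylbut-2-en-1-yl)-1-oxaspiro[2.4]hept-5-en-4-ol | COC1=C(Br)[C@H](O)[C@@]2(C1)O[C@@]2(C)CC=C(C)C | intermediate
9 | (2S,3S)-5-bromo-6-methoxy-2-methyl-2-(3-methylbut-2-en-1-yl)-1-oxaspiro[2.4]hept-5-en-4-one | COC1=C(Br)C(=O)[C@@]2(C1)O[C@@]2(C)CC=C(C)C | intermediate
10 | (2R)-4-bromo-5-methoxy-2-methyl-2-(3-methylbut-2-en-1-yl)cyclohex-4-ene-1,3-dione (ring A as C1 bromide and C6 methyl enol ether) | COC1=C(Br)C(=O)[C@](C)(CC=C(C)C)C(=O)C1 | intermediate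
11 | (6R)-2-bromo-3,5-dimethoxy-6-methyl-6-(3-methylbut-2-en-1-yl)cyclohexa-2,4-dien-1-one | COC1=C(Br)C(=O)[C@](C)(CC=C(C)C)C(OC)=C1 | intermediate
12 | pent-1-ene | C=CCCC | starting material
13 | 9-pentyl-9-borabicyclo[3.3.1]nonane (formed in the flask) | CCCCCB1C2CCCC1CCC2 | intermediate
14 | (6R)-2-hexanoyl-3,5-dimethoxy-6-methyl-6-(3-methylbut-2-en-1-yl)cyclohexa-2,4-dien-1-one | COC1=C(C(=O)CCCCC)C(=O)[C@](C)(CC=C(C)C)C(OC)=C1 | intermediate
15 | (4R)-2-hexanoyl-3,5-dihydroxy-4-methyl-4-(3-methylbut-2-en-1-yl)cyclohexa-2,5-dien-1-one | CCCCCC(=O)C1=C(O)[C@](C)(CC=C(C)C)C(O)=CC1=O | intermediate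
16 | 1-(2,4,6-trihydroxyphenyl)butan-1-one | CCCC(=O)c1c(O)cc(O)cc1O | starting material
17 | 1-(2,6-dihydroxy-4-methoxyphenyl)butan-1-one | CCCC(=O)c1c(O)cc(OC)cc1O | intermediate
18 | 1-{3-[(dimethylamino)methyl]-2,6-dihydroxy-4-methoxyphenyl}butan-1-one | CCCC(=O)c1c(O)cc(OC)c(CN(C)C)c1O | intermediate
19 | 6-butanoyl-5-hydroxy-3-methoxy-2-methylidenecyclohexa-3,5-dien-1-one (formed in the flask) | CCCC(=O)C1=C(O)C=C(OC)C(=C)C1=O | intermediate
20 | (4R)-2-[(3-butanoyl-2,4-dihydroxy-6-methoxyphenyl)methyl]-6-hexanoyl-3,5-dihydroxy-4-methyl-4-(3-methylbut-2-en-1-yl)cyclohexa-2,5-dien-1-one (CNP0219674.1) | CCCCCC(=O)C1=C(O)[C@](C)(CC=C(C)C)C(O)=C(Cc2c(OC)cc(O)c(C(=O)CCC)c2O)C1=O | target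

Total steps: 14. Longest linear sequence: 12 (steps 1–11 and 14).

Steps most likely to fail

Step 8. What may go wrong: ionisation may run ahead of migration, so that the tertiary cation loses a proton or captures fluoride, or the Lewis acid may be held at the vinylogous ester carbonyl so that the epoxide is not activated. The fallback moves the shift to the alcohol oxidation level and sets out from 8. Silylation (Et3SiOTf, 2,6-lutidine, CH2Cl2, −78 °C) should give the silyl ether (2S,3R,4R)-5-bromo-6-methoxy-2-methyl-2-(3-methylbut-2-en-1-yl)-4-[(triethylsilyl)oxy]-1-oxaspiro[2.4]hept-5-ene F1. Methylaluminium bis(4-bromo-2,6-di-tert-butylphenoxide) in CH2Cl2 at −78 °C should then open the same C–O bond with anti migration of the electron-rich siloxy-bearing carbon, the known organoaluminium rearrangement of epoxy silyl ethers to β-siloxy carbonyl compounds. This should give the ring-expanded ketone (5R,6S)-4-bromo-3-methoxy-6-methyl-6-(3-methylbut-2-en-1-yl)-5-[(triethylsilyl)oxy]cyclohex-3-en-1-one F2 with the same sense at the quaternary carbon. Desilylation (HF·pyridine, THF, 0 °C) to the alcohol (5R,6S)-4-bromo-5-hydroxy-3-methoxy-6-methyl-6-(3-methylbut-2-en-1-yl)cyclohex-3-en-1-one F3 and Dess–Martin oxidation come back to the route at 10.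

Step 5. What may go wrong: facial discrimination in the hydride transfer may be poor, since both flanks of the carbonyl are substituted sp2 carbons, or reduction of the vinylogous ester carbonyl may be sluggish. The fallback replaces asymmetric catalysis by a resolution and sets out from 6. Luche reduction (NaBH4, CeCl3·7H2O, MeOH, −20 °C) should give the racemic alcohol (5Z)-2-bromo-3-methoxy-5-(5-methylhex-4-en-2-ylidene)cyclopent-2-en-1-ol F4. Steglich esterification with (2S)-2-methoxy-2-phenylacetic acid (N,N′-dicyclohexylcarbodiimide, 4-(dimethylamino)pyridine, CH2Cl2) and chromatographic separation of the two diastereomers should give the ester (1R,5Z)-2-bromo-3-methoxy-5-(5-methylhex-4-en-2-ylidene)cyclopent-2-en-1-yl (2S)-2-methoxy-2-phenylacetate F5. Its methanolysis (K2CO3, MeOH, 0 °C) comes back to the route at 7; the other diastereomer can be cleaved and oxidised back to 6.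

Step 10. What may go wrong: alkyl transfer to palladium may precede CO insertion, giving the pentyl compound, or oxidative addition at the hindered tetrasubstituted bromide may be slow and end in protodebromination. The fallback builds the acyl group in two non-carbonylative operations and sets out from 11. Nozaki–Hiyama–Kishi addition to hexanal (CrCl2, NiCl2 (cat.), DMF, rt), chemoselective for the aldehyde over the ring ketone, should give the allylic alcohol (6R)-2-(1-hydroxyhexyl)-3,5-dimethoxy-6-methyl-6-(3-methylbut-2-en-1-yl)cyclohexa-2,4-dien-1-one F6 as a mixture of carbinol epimers. Dess–Martin oxidation of that mixture comes back to the route at 14.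

Further compounds
F1 | step 8 | (2S,3R,4R)-5-bromo-6-methoxy-2-methyl-2-(3-methylbut-2-en-1-yl)-4-[(triethylsilyl)oxy]-1-oxaspiro[2.4]hept-5-ene | COC1=C(Br)[C@H](O[Si](CC)(CC)CC)[C@@]2(C1)O[C@@]2(C)CC=C(C)C
F2 | step 8 | (5R,6S)-4-bromo-3-methoxy-6-methyl-6-(3-methylbut-2-en-1-yl)-5-[(triethylsilyl)oxy]cyclohex-3-en-1-one | COC1=C(Br)[C@H](O[Si](CC)(CC)CC)[C@](C)(CC=C(C)C)C(=O)C1
F3 | step 8 | (5R,6S)-4-bromo-5-hydroxy-3-methoxy-6-methyl-6-(3-methylbut-2-en-1-yl)cyclohex-3-en-1-one | COC1=C(Br)[C@H](O)[C@](C)(CC=C(C)C)C(=O)C1
F4 | step 5 | (5Z)-2-bromo-3-methoxy-5-(5-methylhex-4-en-2-ylidene)cyclopent-2-en-1-ol (racemic) | COC1=C(Br)C(O)/C(C1)=C(/C)CC=C(C)C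
F5 | step 5 | (1R,5Z)-2-bromo-3-methoxy-5-(5-methylhex-4-en-2-ylidene)cyclopent-2-en-1-yl (2S)-2-methoxy-2-phenylacetate | COC1=C(Br)[C@H](OC(=O)[C@@H](OC)c2ccccc2)/C(C1)=C(/C)CC=C(C)C
F6 | step 10 | (6R)-2-(1-hydroxyhexyl)-3,5-dimethoxy-6-methyl-6-(3-methylbut-2-en-1-yl)cyclohexa-2,4-dien-1-one (carbinol epimers) | COC1=C(C(O)CCCCC)C(=O)[C@](C)(CC=C(C)C)C(OC)=C1
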